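Each identical cyclohexane end ring is disconnected at the bond between the quaternary gem-dimethyl carbon C1 and the stereogenic C6 that carries the polyene (carotenoid numbering). An acyclic methallyl/vinyl sulfone precursor, held by a cis-3,4-acetonide, is closed by a hydrogen-atom-transfer radical cyclization: the tertiary C1 radical adds 6-exo to C6 of a (1-phenyltetrazol-5-yl) vinyl sulfone. One operation makes the ring, the quaternary C1, the C6 stereocentre (trans to the C5 methyl) and the C7 sulfone needed for olefination. Because the target is twofold symmetric, two such C10 sulfones are joined to the C20 dialdehyde crocetindialdehyde by a double Julia–Kocienski reaction; regioselective sulfation of the equatorial 4-hydroxyls finishes the route.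

Key step: step 9

Remarks on the chemistry
- Carotenoid numbering is used for the end ring: C1 gem-dimethyl carbon, C2 methylene, C3 CH–OH, C4 CH–OSO3H, C5 CH–CH3, C6 CH carrying the chain, C7 first chain carbon. The target is (3R,4S,5R,6R,3'R,4'S,5'R,6'R), all-E; in the chair the 3-oxygen is axial and the 4-oxygen, the 5-methyl and the 6-side chain are equatorial.
- Assumption: the target is delivered as the free bis(hydrogen sulfate) as drawn; the ammonium salt formed first is converted by brief cation exchange.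
- Assumption: compounds 1, 2, 5, 6, 12 and 17 are taken as commercial.

Step 1
Reactants: 1 1-phenyl-1H-tetrazole-5-thiol; 2 diethyl (iodomethyl)phosphonate
Product: 3 diethyl {[(1-phenyl-1H-tetrazol-5-yl)sulfanyl]methyl}phosphonate
Conditions: K2CO3, DMF, 60 °C
Reagents that add atoms: none
Why: The thiolate formed with K2CO3 should displace iodide in an SN2 S-alkylation, the soft sulfur reacting in preference to the ring nitrogens.

Step 2
Reactants: 3 diethyl {[(1-phenyl-1H-tetrazol-5-yl)sulfanyl]methyl}phosphonate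
Product: 4 diethyl {[(1-phenyl-1H-tetrazol-5-yl)sulfonyl]methyl}phosphonate
Conditions: 30% H2O2, (NH4)6Mo7O24·4H2O (cat.), EtOH, 0 °C to rt
Reagents that add atoms: hydrogen peroxide, OO
Why: Molybdate-catalysed peroxide oxidation of a sulfide to the sulfone is the standard entry to tetrazolyl sulfones and leaves the phosphonate untouched.

Step 3
Reactants: 5 (4R)-2,2-dimethyl-1,3-dioxolane-4-carbaldehyde; 6 4,4,5,5-tetramethyl-2-[(2Z)-but-2-en-1-yl]-1,3,2-dioxaborolane
Product: 7 (1S,2R)-1-[(4R)-2,2-dimethyl-1,3-dioxolan-4-yl]-2-methylbut-3-en-1-ol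
Conditions: toluene, 4 Å MS, rt; aqueous work-up
Reagents that add atoms: none
Why: Crotylboration through a closed chair (Zimmerman–Traxler) transition state: the Z-boronate gives the syn OH/CH3 relation and the strong Felkin–Anh (anti) preference of Z-crotylboronates with this α-alkoxy aldehyde sets the (1S) and (2R) centres from the dioxolane carbon, which serves as a control element that is excised in step 6.

Step 4
Reactants: 7 (1S,2R)-1-[(4R)-2,2-dimethyl-1,3-dioxolan-4-yl]-2-methylbut-3-en-1-ol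
Product: 8 tert-butyl{[(1S,2R)-1-[(4R)-2,2-dimethyl-1,3-dioxolan-4-yl]-2-methylbut-3-en-1-yl]oxy}dimethylsilane
Conditions: TBSOTf, 2,6-lutidine, CH2Cl2, −78 to 0 °C
Reagents that add atoms: tert-butyldimethylsilyl trifluoromethanesulfonate, CC(C)(C)[Si](C)(C)OS(=O)(=O)C(F)(F)F
Why: Silylation of the hindered secondary alcohol with the silyl triflate gives an ether that should survive ozone, periodic acid and the allylboration.

Step 5
Reactants: 8 tert-butyl{[(1S,2R)-1-[(4R)-2,2-dimethyl-1,3-dioxolan-4-yl]-2-methylbut-3-en-1-yl]oxy}dimethylsilane; 4 diethyl {[(1-phenyl-1H-tetrazol-5-yl)sulfonyl]methyl}phosphonate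
Product: 10 5-{[(1E,3R,4S)-4-[(tert-butyldimethylsilyl)oxy]-4-[(4R)-2,2-dimethyl-1,3-dioxolan-4-yl]-3-methylbut-1-en-1-yl]sulfonyl}-1-phenyl-1H-tetrazole, via aldehyde 9 (not isolated)
Conditions: O3, CH2Cl2, −78 °C; PPh3, −78 °C to rt; then 4, LiCl, i-Pr2NEt, MeCN, 0 °C to rt
Reagents that add atoms: ozone, [O-][O+]=O (its oxygen is carried only by intermediate 9)
Why: Ozonolysis with reductive work-up gives the α-methyl aldehyde, which is trapped without isolation in a Horner–Wadsworth–Emmons reaction under mild LiCl/amine conditions that avoid epimerization, the lithium-bound adduct collapsing by phosphate loss to the E vinyl sulfone.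

Step 6
Reactants: 10 5-{[(1E,3R,4S)-4-[(tert-butyldimethylsilyl)oxy]-4-[(4R)-2,2-dimethyl-1,3-dioxolan-4-yl]-3-methylbut-1-en-1-yl]sulfonyl}-1-phenyl-1H-tetrazole
Product: 11 (2S,3R,4E)-2-[(tert-butyldimethylsilyl)oxy]-3-methyl-5-[(1-phenyl-1H-tetrazol-5-yl)sulfonyl]pent-4-enal
Conditions: H5IO6, EtOAc, rt
Reagents that add atoms: none
Why: Periodic acid hydrolyses the terminal acetonide and cleaves the liberated 1,2-diol (Malaprade glycol cleavage) in one operation, so that the used control centre becomes the C3 aldehyde while the silyl ether and the vinyl sulfone stay intact.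

Step 7
Reactants: 11 (2S,3R,4E)-2-[(tert-butyldimethylsilyl)oxy]-3-methyl-5-[(1-phenyl-1H-tetrazol-5-yl)sulfonyl]pent-4-enal; 12 4,4,5,5-tetramethyl-2-(2-methylprop-2-en-1-yl)-1,3,2-dioxaborolane
Product: 13 (4R,5S,6R,7E)-5-[(tert-butyldimethylsilyl)oxy]-2,6-dimethyl-8-[(1-phenyl-1H-tetrazol-5-yl)sulfonyl]octa-1,7-dien-4-ol
Conditions: (R)-3,3'-bis(2,4,6-triisopropylphenyl)-1,1'-binaphthyl-2,2'-diyl hydrogen phosphate (5 mol %), toluene, 4 Å MS, −30 °C
Reagents that add atoms: none
Why: Chiral-phosphoric-acid-catalysed allylboration through a chair transition state: the (R) catalyst is expected to direct the methallyl group to the re face, which coincides with the Felkin–Anh (anti) preference of the α-silyloxy aldehyde and sets the (4R) carbinol, and the neutral boronate does not touch the vinyl sulfone.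

Step 8
Reactants: 13 (4R,5S,6R,7E)-5-[(tert-butyldimethylsilyl)oxy]-2,6-dimethyl-8-[(1-phenyl-1H-tetrazol-5-yl)sulfonyl]octa-1,7-dien-4-ol
Product: 15 5-({(1E,3R)-3-[(4S,5R)-2,2-dimethyl-5-(2-methylprop-2-en-1-yl)-1,3-dioxolan-4-yl]but-1-en-1-yl}sulfonyl)-1-phenyl-1H-tetrazole, via diol 14 (not isolated)
Conditions: camphorsulfonic acid (cat.), MeOH, rt; then 2,2-dimethoxypropane, acetone, rt
Reagents that add atoms: 2,2-dimethoxypropane, COC(C)(C)OC
Why: Acid-catalysed methanolysis of the silyl ether followed by transketalization ties the anti-diol into the cis-dioxolane, under acidic conditions in which oxa-Michael addition to the vinyl sulfone should not occur.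

Step 9
Reactants: 15 5-({(1E,3R)-3-[(4S,5R)-2,2-dimethyl-5-(2-methylprop-2-en-1-yl)-1,3-dioxolan-4-yl]but-1-en-1-yl}sulfonyl)-1-phenyl-1H-tetrazole
Product: 16 (3aS,4R,5R,7aR)-2,2,4,6,6-pentamethyl-5-{[(1-phenyl-1H-tetrazol-5-yl)sulfonyl]methyl}hexahydro-2H-1,3-benzodioxole
Conditions: Fe(acac)3 (30 mol %), PhSiH3, EtOH/ethylene glycol (5:1), degassed, 60 °C
Reagents that add atoms: none
Why: Fe(acac)3 and PhSiH3 form an iron hydride that transfers a hydrogen atom to the terminal CH2 of the electron-rich 1,1-disubstituted alkene, so that a tertiary radical arises at C1; this nucleophilic radical adds to the electron-poor β-carbon C6 of the vinyl sulfone, and the α-sulfonyl radical at C7 is reduced by divalent iron and protonated by ethanol. The closest known reaction type is the metal-hydride hydrogen-atom-transfer reductive olefin coupling (radical conjugate addition of unactivated alkenes to vinyl sulfones and enones), used here in its intramolecular form. The cyclohexane ring is closed in the 6-exo-trig mode, and the C1–C6 bond, the quaternary C1 and the C7 methylene sulfone arise together. The new stereocentre C6 is controlled by the substrate: in the chair-like transition state the C5 methyl and the C6=C7 acceptor both lie pseudo-equatorial on a ring that is already cis-fused to the dioxolane, which should give the 5,6-trans product with the (6R) configuration of the target. The step needs hydrogen-atom transfer to the methallyl alkene and not to the acceptor, 6-exo and not 7-endo attack, and ring closure before the radical is reduced; polarity matching, the short cis-dioxolane tether and the absence of other alkenes secure this.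

Step 10
Reactants: 16 (3aS,4R,5R,7aR)-2,2,4,6,6-pentamethyl-5-{[(1-phenyl-1H-tetrazol-5-yl)sulfonyl]methyl}hexahydro-2H-1,3-benzodioxole (2.3 equiv); 17 (2E,4E,6E,8E,10E,12E,14E)-2,6,11,15-tetramethylhexadeca-2,4,6,8,10,12,14-heptaenedial (crocetindialdehyde)
Product: 18 (3R,4S,5R,6R,3'R,4'S,5'R,6'R)-3,4:3',4'-bis-O-isopropylidene-5,6,5',6'-tetrahydro-β,β-carotene-3,4,3',4'-tetrol (all-E)
Conditions: KN(SiMe3)2, THF, −78 °C; then 17, −78 °C to rt, dark, argon; aq. NH4Cl
Reagents that add atoms: none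
Why: Double Julia–Kocienski olefination: each metalated sulfone adds to an aldehyde terminus, and Smiles rearrangement with loss of SO2 and the tetrazololate should give the two C7=C8 bonds with the E selectivity typical of phenyltetrazolyl sulfones with a potassium counter-ion, while the non-acidic C6 keeps its configuration.

Step 11
Reactants: 18 (3R,4S,5R,6R,3'R,4'S,5'R,6'R)-3,4:3',4'-bis-O-isopropylidene-5,6,5',6'-tetrahydro-β,β-carotene-3,4,3',4'-tetrol
Product: 19 (3R,4S,5R,6R,3'R,4'S,5'R,6'R)-5,6,5',6'-tetrahydro-β,β-carotene-3,4,3',4'-tetrol (all-E)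
Conditions: AcOH/H2O/THF, 45 °C, dark, argon
Reagents that add atoms: none
Why: Mild acid hydrolysis of the two cyclic acetals frees the cis-diols, and the polyene should tolerate it because no hydroxyl is allylic to the chain in these 5,6-dihydro rings.

Step 12
Reactants: 19 (3R,4S,5R,6R,3'R,4'S,5'R,6'R)-5,6,5',6'-tetrahydro-β,β-carotene-3,4,3',4'-tetrol
Product: 21 (3R,4S,5R,6R,3'R,4'S,5'R,6'R)-5,6,5',6'-tetrahydro-β,β-carotene-3,4,3',4'-tetrol 4,4'-bis(hydrogen sulfate) (all-E), via stannylene acetal 20 (not isolated)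
Conditions: Bu2SnO, toluene/MeOH, reflux with removal of water, dark; then SO3·NMe3, DMF, rt; then H+ ion-exchange resin, MeOH, 0 °C
Reagents that add atoms: sulfur trioxide–trimethylamine complex, C[N+](C)(C)S(=O)(=O)[O-]; dibutyltin oxide, CCCC[Sn](=O)CCCC (its tin is carried only by intermediate 20)
Why: Dibutylstannylene acetals of cis-1,2-diols on six-membered rings raise the nucleophilicity of the equatorial oxygen, so that tin-mediated O-sulfation should take place at the equatorial 4-oxygen and leave the axial 3-hydroxyl, which is shielded by the 1,3-diaxial methyl, free.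

Compound list
1 | 1-phenyl-1H-tetrazole-5-thiol | Sc1nnnn1-c1ccccc1 | starting material
2 | diethyl (iodomethyl)phosphonate | CCOP(=O)(CI)OCC | starting material
3 | diethyl {[(1-phenyl-1H-tetrazol-5-yl)sulfanyl]methyl}phosphonate | CCOP(=O)(CSc1nnnn1-c1ccccc1)OCC | intermediate
4 | diethyl {[(1-phenyl-1H-tetrazol-5-yl)sulfonyl]methyl}phosphonate | CCOP(=O)(CS(=O)(=O)c1nnnn1-c1ccccc1)OCC | intermediate
5 | (4R)-2,2-dimethyl-1,3-dioxolane-4-carbaldehyde | O=C[C@H]1COC(C)(C)O1 | starting material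
6 | 4,4,5,5-tetramethyl-2-[(2Z)-but-2-en-1-yl]-1,3,2-dioxaborolane | C/C=C\CB1OC(C)(C)C(C)(C)O1 | starting material
7 | (1S,2R)-1-[(4R)-2,2-dimethyl-1,3-dioxolan-4-yl]-2-methylbut-3-en-1-ol | C=C[C@@H](C)[C@H](O)[C@H]1COC(C)(C)O1 | intermediate
8 | tert-butyl{[(1S,2R)-1-[(4R)-2,2-dimethyl-1,3-dioxolan-4-yl]-2-methylbut-3-en-1-yl]oxy}dimethylsilane | C=C[C@@H](C)[C@H](O[Si](C)(C)C(C)(C)C)[C@H]1COC(C)(C)O1 | intermediate
9 | (2S,3S)-3-[(tert-butyldimethylsilyl)oxy]-3-[(4R)-2,2-dimethyl-1,3-dioxolan-4-yl]-2-methylpropanal | O=C[C@@H](C)[C@H](O[Si](C)(C)C(C)(C)C)[C@H]1COC(C)(C)O1 | intermediate (not isolated)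
10 | 5-{[(1E,3R,4S)-4-[(tert-butyldimethylsilyl)oxy]-4-[(4R)-2,2-dimethyl-1,3-dioxolan-4-yl]-3-methylbut-1-en-1-yl]sulfonyl}-1-phenyl-1H-tetrazole | O=S(=O)(/C=C/[C@@H](C)[C@H](O[Si](C)(C)C(C)(C)C)[C@H]1COC(C)(C)O1)c1nnnn1-c1ccccc1 | intermediate
11 | (2S,3R,4E)-2-[(tert-butyldimethylsilyl)oxy]-3-methyl-5-[(1-phenyl-1H-tetrazol-5-yl)sulfonyl]pent-4-enal | O=S(=O)(/C=C/[C@@H](C)[C@H](O[Si](C)(C)C(C)(C)C)C=O)c1nnnn1-c1ccccc1 | intermediate
12 | 4,4,5,5-tetramethyl-2-(2-methylprop-2-en-1-yl)-1,3,2-dioxaborolane | C=C(C)CB1OC(C)(C)C(C)(C)O1 | starting material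
13 | (4R,5S,6R,7E)-5-[(tert-butyldimethylsilyl)oxy]-2,6-dimethyl-8-[(1-phenyl-1H-tetrazol-5-yl)sulfonyl]octa-1,7-dien-4-ol | O=S(=O)(/C=C/[C@@H](C)[C@H](O[Si](C)(C)C(C)(C)C)[C@H](O)CC(C)=C)c1nnnn1-c1ccccc1 | intermediate
14 | (4R,5S,6R,7E)-2,6-dimethyl-8-[(1-phenyl-1H-tetrazol-5-yl)sulfonyl]octa-1,7-diene-4,5-diol | O=S(=O)(/C=C/[C@@H](C)[C@H](O)[C@H](O)CC(C)=C)c1nnnn1-c1ccccc1 | intermediate (not isolated)
15 | 5-({(1E,3R)-3-[(4S,5R)-2,2-dimethyl-5-(2-methylprop-2-en-1-yl)-1,3-dioxolan-4-yl]but-1-en-1-yl}sulfonyl)-1-phenyl-1H-tetrazole | O=S(=O)(/C=C/[C@@H](C)[C@@H]1OC(C)(C)O[C@@H]1CC(C)=C)c1nnnn1-c1ccccc1 | intermediate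
16 | (3aS,4R,5R,7aR)-2,2,4,6,6-pentamethyl-5-{[(1-phenyl-1H-tetrazol-5-yl)sulfonyl]methyl}hexahydro-2H-1,3-benzodioxole | O=S(=O)(C[C@@H]1[C@@H](C)[C@@H]2OC(C)(C)O[C@@H]2CC1(C)C)c1nnnn1-c1ccccc1 | intermediate
17 | (2E,4E,6E,8E,10E,12E,14E)-2,6,11,15-tetramethylhexadeca-2,4,6,8,10,12,14-heptaenedial (crocetindialdehyde) | CC(/C=C/C=C(C)/C=O)=C\C=C\C=C(C)\C=C\C=C(C)\C=O | starting material
18 | (3R,4S,5R,6R,3'R,4'S,5'R,6'R)-3,4:3',4'-bis-O-isopropylidene-5,6,5',6'-tetrahydro-β,β-carotene-3,4,3',4'-tetrol (all-E) | CC(/C=C/C=C(C)/C=C/[C@@H]1[C@@H](C)[C@@H]2OC(C)(C)O[C@@H]2CC1(C)C)=C\C=C\C=C(C)\C=C\C=C(C)\C=C\[C@@H]1[C@@H](C)[C@@H]2OC(C)(C)O[C@@H]2CC1(C)C | intermediate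
19 | (3R,4S,5R,6R,3'R,4'S,5'R,6'R)-5,6,5',6'-tetrahydro-β,β-carotene-3,4,3',4'-tetrol (all-E) | CC(/C=C/C=C(C)/C=C/[C@@H]1[C@@H](C)[C@H](O)[C@H](O)CC1(C)C)=C\C=C\C=C(C)\C=C\C=C(C)\C=C\[C@@H]1[C@@H](C)[C@H](O)[C@H](O)CC1(C)C | intermediate
20 | 3,4:3',4'-bis-O-(dibutylstannylene) acetal of tetrol 19 | CC(/C=C/C=C(C)/C=C/[C@@H]1[C@@H](C)[C@@H]2O[Sn](CCCC)(CCCC)O[C@@H]2CC1(C)C)=C\C=C\C=C(C)\C=C\C=C(C)\C=C\[C@@H]1[C@@H](C)[C@@H]2O[Sn](CCCC)(CCCC)O[C@@H]2CC1(C)C | intermediate (not isolated)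
21 | (3R,4S,5R,6R,3'R,4'S,5'R,6'R)-5,6,5',6'-tetrahydro-β,β-carotene-3,4,3',4'-tetrol 4,4'-bis(hydrogen sulfate) (all-E) | CC(/C=C/C=C(C)/C=C/[C@@H]1[C@@H](C)[C@H](OS(=O)(=O)O)[C@H](O)CC1(C)C)=C\C=C\C=C(C)\C=C\C=C(C)\C=C\[C@@H]1[C@@H](C)[C@H](OS(=O)(=O)O)[C@H](O)CC1(C)C | target

Total step count: 12 (steps 1 and 2 make the phosphonate reagent 4; steps 3 to 12 are the main line).
Longest linear sequence: 10 steps (steps 3 to 12).

Steps most likely to fail

1. Step 9 (key step). The tertiary radical may be reduced by the hydride source before it closes the ring, which would amount to hydrogenation of the methallyl group. The tetrazolyl sulfone may also be degraded under the hydridic, alcoholic conditions at 60 °C. The fallback sets out from 15 and comes back at 16; it forms the same C1 radical without a hydride donor in the ring-closing step. Mukaiyama hydration of 15 (Co(acac)2, PhSiH3, O2, i-PrOH, rt), in which oxygen should intercept the radical faster than it can cyclize, would give the tertiary alcohol 1-[(4R,5S)-2,2-dimethyl-5-{(2R,3E)-4-[(1-phenyl-1H-tetrazol-5-yl)sulfonyl]but-3-en-2-yl}-1,3-dioxolan-4-yl]-2-methylpropan-2-ol F1. Acylation with methyl chlorooxoacetate (Et3N, DMAP, CH2Cl2) would give the methyl oxalate F2, and careful saponification with CsOH (THF/H2O, 0 °C) the cesium oxalate F3. Visible-light photoredox fragmentation of F3 (Ir[dF(CF3)ppy]2(dtbbpy)PF6, DME/DMF, H2O, blue LEDs, rt) loses two molecules of CO2; the tertiary radical then has no fast hydrogen donor as competitor and should close to 16 in a Giese cyclization.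

2. Step 12. The two hydroxyls of each cis-diol may not be discriminated well enough, giving sulfation at O3 or over-sulfation, and the polyene may isomerize during the hot stannylene formation. The fallback sets out from 19 and comes back at 21; it replaces tin activation by temporary protection of the axial hydroxyl. Trimethyl orthoacetate with camphorsulfonic acid (cat.) in CH2Cl2 would give the bis(cyclic methyl orthoacetate) F8. Its hydrolysis with aqueous AcOH is known to open such orthoesters to the axial ester and would give the 3,3'-di-O-acetyl tetrol F9 with free equatorial 4-hydroxyls. Sulfation with SO3·pyridine in DMF would give the 3,3'-di-O-acetyl 4,4'-bis(hydrogen sulfate) F10. Methanolysis of the acetates (K2CO3, MeOH), which sulfate monoesters tolerate, and cation exchange would give 21.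

3. Step 10. The β-branched, hindered sulfonyl carbanion may add only slowly to the sparingly soluble, weakly electrophilic polyene dialdehyde, so that the second olefination stays incomplete and E selectivity erodes. The fallback sets out from 16 and comes back at 18; it moves the union to the classical C15 + C10 + C15 double Wittig condensation. Julia–Kocienski olefination of 16 with the small, reactive aldehyde ethyl (2E)-3-methyl-4-oxobut-2-enoate (KN(SiMe3)2, THF, −78 °C) would give ethyl (2E,4E)-3-methyl-5-[(3aS,4R,5R,7aR)-2,2,4,6,6-pentamethylhexahydro-2H-1,3-benzodioxol-5-yl]penta-2,4-dienoate F4. Reduction with i-Bu2AlH would give the dienol F5, PBr3 (pyridine, Et2O, 0 °C) the allylic bromide F6, and PPh3 the phosphonium bromide F7. Double Wittig reaction of F7 (2 equiv) with commercial (2E,4E,6E)-2,7-dimethylocta-2,4,6-trienedial (NaOMe, CH2Cl2/MeOH), followed by thermal equilibration of the new 11,12 double bonds to E, would give 18.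

Further compounds
F1 | step 9 | 1-[(4R,5S)-2,2-dimethyl-5-{(2R,3E)-4-[(1-phenyl-1H-tetrazol-5-yl)sulfonyl]but-3-en-2-yl}-1,3-dioxolan-4-yl]-2-methylpropan-2-ol | O=S(=O)(/C=C/[C@@H](C)[C@@H]1OC(C)(C)O[C@@H]1CC(C)(C)O)c1nnnn1-c1ccccc1
F2 | step 9 | methyl 1-[(4R,5S)-2,2-dimethyl-5-{(2R,3E)-4-[(1-phenyl-1H-tetrazol-5-yl)sulfonyl]but-3-en-2-yl}-1,3-dioxolan-4-yl]-2-methylpropan-2-yl oxalate | O=S(=O)(/C=C/[C@@H](C)[C@@H]1OC(C)(C)O[C@@H]1CC(C)(C)OC(=O)C(=O)OC)c1nnnn1-c1ccccc1
F3 | step 9 | cesium 1-[(4R,5S)-2,2-dimethyl-5-{(2R,3E)-4-[(1-phenyl-1H-tetrazol-5-yl)sulfonyl]but-3-en-2-yl}-1,3-dioxolan-4-yl]-2-methylpropan-2-yl oxalate | O=S(=O)(/C=C/[C@@H](C)[C@@H]1OC(C)(C)O[C@@H]1CC(C)(C)OC(=O)C(=O)[O-])c1nnnn1-c1ccccc1.[Cs+]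
F4 | step 10 | ethyl (2E,4E)-3-methyl-5-[(3aS,4R,5R,7aR)-2,2,4,6,6-pentamethylhexahydro-2H-1,3-benzodioxol-5-yl]penta-2,4-dienoate | CCOC(=O)/C=C(C)/C=C/[C@@H]1[C@@H](C)[C@@H]2OC(C)(C)O[C@@H]2CC1(C)C
F5 | step 10 | (2E,4E)-3-methyl-5-[(3aS,4R,5R,7aR)-2,2,4,6,6-pentamethylhexahydro-2H-1,3-benzodioxol-5-yl]penta-2,4-dien-1-ol | OC/C=C(C)/C=C/[C@@H]1[C@@H](C)[C@@H]2OC(C)(C)O[C@@H]2CC1(C)C
F6 | step 10 | (3aS,4R,5R,7aR)-5-[(1E,3E)-5-bromo-3-methylpenta-1,3-dien-1-yl]-2,2,4,6,6-pentamethylhexahydro-2H-1,3-benzodioxole | BrC/C=C(C)/C=C/[C@@H]1[C@@H](C)[C@@H]2OC(C)(C)O[C@@H]2CC1(C)C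
F7 | step 10 | {(2E,4E)-3-methyl-5-[(3aS,4R,5R,7aR)-2,2,4,6,6-pentamethylhexahydro-2H-1,3-benzodioxol-5-yl]penta-2,4-dien-1-yl}triphenylphosphonium bromide | [Br-].c1ccc(cc1)[P+](c1ccccc1)(c1ccccc1)C/C=C(C)/C=C/[C@@H]1[C@@H](C)[C@@H]2OC(C)(C)O[C@@H]2CC1(C)C
F8 | step 12 | 3,4:3',4'-bis-O-(1-methoxyethylidene) derivative of tetrol 19 (orthoester carbons as a mixture of epimers) | CC(/C=C/C=C(C)/C=C/[C@@H]1[C@@H](C)[C@@H]2OC(C)(OC)O[C@@H]2CC1(C)C)=C\C=C\C=C(C)\C=C\C=C(C)\C=C\[C@@H]1[C@@H](C)[C@@H]2OC(C)(OC)O[C@@H]2CC1(C)C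
F9 | step 12 | (3R,4S,5R,6R,3'R,4'S,5'R,6'R)-5,6,5',6'-tetrahydro-β,β-carotene-3,4,3',4'-tetrol 3,3'-diacetate | CC(/C=C/C=C(C)/C=C/[C@@H]1[C@@H](C)[C@H](O)[C@H](OC(C)=O)CC1(C)C)=C\C=C\C=C(C)\C=C\C=C(C)\C=C\[C@@H]1[C@@H](C)[C@H](O)[C@H](OC(C)=O)CC1(C)C
F10 | step 12 | (3R,4S,5R,6R,3'R,4'S,5'R,6'R)-5,6,5',6'-tetrahydro-β,β-carotene-3,4,3',4'-tetrol 3,3'-diacetate 4,4'-bis(hydrogen sulfate) | CC(/C=C/C=C(C)/C=C/[C@@H]1[C@@H](C)[C@H](OS(=O)(=O)O)[C@H](OC(C)=O)CC1(C)C)=C\C=C\C=C(C)\C=C\C=C(C)\C=C\[C@@H]1[C@@H](C)[C@H](OS(=O)(=O)O)[C@H](OC(C)=O)CC1(C)C
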